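## Retrosynthetic overview
1. 26 ⇒ dienol 24. Both oxiranes come last, by peracid oxidation of the (1(10)Z,4E)-germacradienolide: OH-directed at C1=C10, peripheral at C4=C5.
2. 24 ⇒ alcohol 20 (angelate put on O8) ⇒ acyclic oxidised (2E,6Z)-farnesane 16. One CrCl2 operation forms C6–C7 (the farnesyl C1–C10 bond) and lets O6 close on C12.
3. 16 ⇒ three C5 units plus an acrylate cap. C2–C3 comes from a vinylogous Mukaiyama aldol, C8–C9 from a vinylogous aldol–lactonisation (a temporary ring that fixes the Z olefin and C8), and C7=C11 from cross-metathesis.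
4. Ring order: ten-membered carbocycle → γ-lactone (same flask) → 1,10-oxirane → 4,5-oxirane (same flask).

Assumption: the SMILES is read literally in germacrane numbering (1R,2S,4R,5R,6S,7R,8S,10S; cis-1,10-oxirane, trans-4,5-oxirane, 2α-OH, 8α-OAng, trans-6α,12-lactone), and each chiral catalyst is used as the antipode that gives the configuration drawn.

## Route (germacrane numbering is used for chain atoms)

Step 1
Reactants: 1 3-methylbut-2-enoyl chloride; 2 phenol
Product: 4 phenyl 3-methylbut-3-enoate, via isopropenylketene 3 (not isolated)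
Conditions: Et3N (1.3 equiv), CH2Cl2, −78 to 0 °C
Reagents that add atoms: none
Why: Deconjugative esterification: Et3N dehydrochlorinates 1 to vinylketene 3, and phenol adds with kinetic α-protonation, giving the β,γ-unsaturated ester needed as pronucleophile; no stereocentre is formed.

Step 2
Reactants: 4 phenyl 3-methylbut-3-enoate; 5 acrolein
Product: 7 (6S)-6-ethenyl-4-methyl-5,6-dihydro-2H-pyran-2-one, via hydroxy dienoate 6 (not isolated)
Conditions: Cu(MeCN)4PF6 (5 mol %), DTBM-SEGPHOS (6 mol %, antipode giving (6S)-7), Et3N (10 mol %), THF, −40 °C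
Reagents that add atoms: none
Why: Catalytic asymmetric direct vinylogous aldol addition then lactonisation: the monovalent-copper/amine pair enolises 4 to an s-cis dienolate that attacks acrolein through its γ-carbon inside the chiral phosphine pocket (sets C8 as S), and only the Z-alkoxide 6 can expel phenoxide, so ring closure fixes the future 1(10) olefin as Z.

Step 3
Reactants: 7 (6S)-6-ethenyl-4-methyl-5,6-dihydro-2H-pyran-2-one
Product: 9 (2Z,5S)-N-methoxy-N,3-dimethyl-5-(triethylsilyloxy)hepta-2,6-dienamide, via hydroxy amide 8 (not isolated)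
Conditions: MeNH(OMe)·HCl, AlMe3, CH2Cl2, 0 °C; then 2,6-lutidine, Et3SiOTf, 0 °C
Reagents that add atoms: N,O-dimethylhydroxylamine hydrochloride CNOC.Cl; triethylsilyl triflate CC[Si](CC)(CC)OS(=O)(=O)C(F)(F)F
Why: Weinreb aminolysis of the lactone by the weakly basic aluminium amide, then in-situ O-silylation: capping O8 stops relactonisation and later lactol formation, and C8 and the Z olefin are not touched.

Step 4
Reactants: 9 (2Z,5S)-N-methoxy-N,3-dimethyl-5-(triethylsilyloxy)hepta-2,6-dienamide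
Product: 10 (2Z,5S)-3-methyl-5-(triethylsilyloxy)hepta-2,6-dienal
Conditions: iBu2AlH (1.2 equiv), THF, −78 °C; aq. KNaC4H4O6
Reagents that add atoms: none
Why: Weinreb amide reduction: the chelated tetrahedral aluminium adduct survives until work-up, so reduction stops at the neral-type Z-enal, and no other carbonyl group is present.

Step 5
Reactants: 11 3-methylbut-2-enal (prenal)
Product: 12 (E)-tert-butyl(dimethyl)[(3-methylbuta-1,3-dien-1-yl)oxy]silane
Conditions: tBuMe2SiOTf, Et3N, Et2O, 0 to 23 °C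
Reagents that add atoms: tert-butyldimethylsilyl triflate CC(C)(C)[Si](C)(C)OS(=O)(=O)C(F)(F)F
Why: Soft enolisation and O-silylation of an enal through its γ-methyl group gives the (E)-dienoxysilane; no stereocentre is formed.

Step 6
Reactants: 10 (2Z,5S)-3-methyl-5-(triethylsilyloxy)hepta-2,6-dienal; 12 (E)-tert-butyl(dimethyl)[(3-methylbuta-1,3-dien-1-yl)oxy]silane
Product: 14 (2E,5S,6Z,9S)-5-(tert-butyldimethylsilyloxy)-3,7-dimethyl-9-(triethylsilyloxy)undeca-2,6,10-trienal, via aldol 13 (not isolated)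
Conditions: B-phenyl oxazaborolidinone from N-tosyl-D-tryptophan and PhBCl2 (50 mol %), iPrOH (1.1 equiv), EtCN, −78 °C; then 2,6-lutidine, tBuMe2SiOTf, −78 to 0 °C
Reagents that add atoms: tert-butyldimethylsilyl triflate CC(C)(C)[Si](C)(C)OS(=O)(=O)C(F)(F)F
Why: Enantioselective vinylogous Mukaiyama aldol reaction: the boron Lewis acid binds the aldehyde of 10 and shields one face, the s-trans dienoxysilane attacks through its γ-carbon (gives the E-enal directly and sets C2 as S under catalyst control, C8 being remote), and capping O2 as the TBS ether keeps O2 and O8 distinguishable.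

Step 7
Reactants: 14 (2E,5S,6Z,9S)-5-(tert-butyldimethylsilyloxy)-3,7-dimethyl-9-(triethylsilyloxy)undeca-2,6,10-trienal; 15 methyl 2-(bromomethyl)acrylate
Product: 16 methyl (2Z,4S,6Z,8S,10E)-2-(bromomethyl)-8-(tert-butyldimethylsilyloxy)-6,10-dimethyl-12-oxo-4-(triethylsilyloxy)dodeca-2,6,10-trienoate
Conditions: 15 (5 equiv), second-generation Hoveyda–Grubbs catalyst RuCl2(H2IMes)(=CH-C6H4-2-OiPr) (10 mol %), toluene, 60 °C, argon sparge
Reagents that add atoms: none
Why: Olefin cross-metathesis: only the monosubstituted C7 olefin of 14 can initiate, the 1,1-disubstituted acrylate 15 does not homodimerise, and loss of ethylene drives formation of the thermodynamic trisubstituted enoate (C8 trans to the ester); no stereocentre is touched.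

Step 8
Reactants: 16 methyl (2Z,4S,6Z,8S,10E)-2-(bromomethyl)-8-(tert-butyldimethylsilyloxy)-6,10-dimethyl-12-oxo-4-(triethylsilyloxy)dodeca-2,6,10-trienoate
Product: 20 (1(10)Z,4E)-2α-(tert-butyldimethylsilyloxy)-8α-hydroxygermacra-1(10),4,11(13)-trien-6α,12-olide (6βH 7αH), via allylchromium reagent 17 (not isolated), via hydroxy ester 18 (not isolated), via TES lactone 19 (not isolated)
Conditions: CrCl2 (10 equiv), THF–DMF 10:1, 16 added over 20 h (final 1 mM), 23 °C; aq. work-up, crude; then AcOH–THF–H2O 3:1:1, 23 °C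
Reagents that add atoms: none
Why: Intramolecular Nozaki–Hiyama–Kishi-type allylation followed by lactonisation: the equilibrating allylchromium reacts at C7 through a Zimmerman–Traxler chair with C5 and C8 equatorial (6,7-anti, hence the trans-lactone); A(1,3) strain holds H8 in the allyl plane, so the tethered aldehyde arrives on the C9 face opposite the non-leaving silyloxy group (7αH relative to 8α-O); O6 then closes on the methyl ester, and mild acid removes only the TES group.

Step 9
Reactants: 20 (1(10)Z,4E)-2α-(tert-butyldimethylsilyloxy)-8α-hydroxygermacra-1(10),4,11(13)-trien-6α,12-olide; 21 angelic acid ((Z)-2-methylbut-2-enoic acid)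
Product: 23 (1(10)Z,4E)-8α-angeloyloxy-2α-(tert-butyldimethylsilyloxy)germacra-1(10),4,11(13)-trien-6α,12-olide, via mixed anhydride 22 (not isolated)
Conditions: 21, 2,4,6-Cl3C6H2COCl, Et3N, toluene, 23 °C; then 20, 80 °C
Reagents that add atoms: none
Why: Yamaguchi-type mixed-anhydride esterification run without a nucleophilic catalyst: the alcohol attacks the less hindered angeloyl carbonyl, the Z geometry of the acid is kept, O8 is the only free hydroxyl group, and C8 is retained.

Step 10
Reactants: 23 (1(10)Z,4E)-8α-angeloyloxy-2α-(tert-butyldimethylsilyloxy)germacra-1(10),4,11(13)-trien-6α,12-olide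
Product: 26 CNP0388761.1 (8α-angeloyloxy-2α-hydroxy-1β,10β:4α,5β-diepoxygermacr-11(13)-en-6α,12-olide), via dienol 24 (not isolated), via monoepoxide 25 (not isolated)
Conditions: HF·pyridine, THF, 0 to 23 °C; Me3SiOMe quench, evaporate; then mCPBA (2.6 equiv), NaHCO3, CH2Cl2, 0 to 23 °C
Reagents that add atoms: 3-chloroperbenzoic acid O=C(OO)c1cccc(Cl)c1
Why: Fluoride desilylation then double Prilezhaev epoxidation:
- At C1=C10, A(1,3) strain puts H2 in the olefin plane and the 2-OH on the outer face, and hydrogen-bonded delivery there gives the threo cis-oxirane (1R,10S).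
- At C4=C5, A(1,3) strain with C15 puts H6 in plane and C7 inside the ring, so attack on the outer face gives 4R,5R.
- The two electron-poor olefins are inert.

## Compound list
1 | 3-methylbut-2-enoyl chloride | CC(C)=CC(=O)Cl | starting material
2 | phenol | Oc1ccccc1 | starting material
3 | isopropenylketene | C=C(C)C=C=O | intermediate
4 | phenyl 3-methylbut-3-enoate | C=C(C)CC(=O)Oc1ccccc1 | intermediate
5 | acrolein | C=CC=O | starting material
6 | phenyl (2Z,5S)-5-hydroxy-3-methylhepta-2,6-dienoate | O=C(Oc1ccccc1)/C=C(/C)C[C@H](O)C=C | intermediate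
7 | (6S)-6-ethenyl-4-methyl-5,6-dihydro-2H-pyran-2-one | C=C[C@@H]1CC(C)=CC(=O)O1 | intermediate
8 | (2Z,5S)-5-hydroxy-N-methoxy-N,3-dimethylhepta-2,6-dienamide | CON(C)C(=O)/C=C(/C)C[C@H](O)C=C | intermediate
9 | (2Z,5S)-N-methoxy-N,3-dimethyl-5-(triethylsilyloxy)hepta-2,6-dienamide | CON(C)C(=O)/C=C(/C)C[C@H](O[Si](CC)(CC)CC)C=C | intermediate
10 | (2Z,5S)-3-methyl-5-(triethylsilyloxy)hepta-2,6-dienal | O=C/C=C(/C)C[C@H](O[Si](CC)(CC)CC)C=C | intermediate
11 | 3-methylbut-2-enal | CC(C)=CC=O | starting material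
12 | (E)-tert-butyl(dimethyl)[(3-methylbuta-1,3-dien-1-yl)oxy]silane | C=C(C)/C=C/O[Si](C)(C)C(C)(C)C | intermediate
13 | (2E,5S,6Z,9S)-5-hydroxy-3,7-dimethyl-9-(triethylsilyloxy)undeca-2,6,10-trienal | O=C/C=C(\C)C[C@H](O)/C=C(/C)C[C@H](O[Si](CC)(CC)CC)C=C | intermediate
14 | (2E,5S,6Z,9S)-5-(tert-butyldimethylsilyloxy)-3,7-dimethyl-9-(triethylsilyloxy)undeca-2,6,10-trienal | O=C/C=C(\C)C[C@H](O[Si](C)(C)C(C)(C)C)/C=C(/C)C[C@H](O[Si](CC)(CC)CC)C=C | intermediate
15 | methyl 2-(bromomethyl)acrylate | C=C(CBr)C(=O)OC | starting material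
16 | methyl (2Z,4S,6Z,8S,10E)-2-(bromomethyl)-8-(tert-butyldimethylsilyloxy)-6,10-dimethyl-12-oxo-4-(triethylsilyloxy)dodeca-2,6,10-trienoate | COC(=O)/C(CBr)=C/[C@@H](O[Si](CC)(CC)CC)C/C(C)=C\[C@@H](O[Si](C)(C)C(C)(C)C)C/C(C)=C/C=O | intermediate
17 | allylchromium dichloride derived from 16 (CrCl2 in place of Br at C13) | COC(=O)/C(C[Cr](Cl)Cl)=C/[C@@H](O[Si](CC)(CC)CC)C/C(C)=C\[C@@H](O[Si](C)(C)C(C)(C)C)C/C(C)=C/C=O | intermediate
18 | methyl (1(10)Z,4E)-6α-hydroxy-2α-(tert-butyldimethylsilyloxy)-8α-(triethylsilyloxy)germacra-1(10),4,11(13)-trien-12-oate (7αH) | C1/C(C)=C\[C@@H](O[Si](C)(C)C(C)(C)C)C/C(C)=C/[C@@H](O)[C@H](C(=C)C(=O)OC)[C@H]1O[Si](CC)(CC)CC | intermediate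
19 | (1(10)Z,4E)-2α-(tert-butyldimethylsilyloxy)-8α-(triethylsilyloxy)germacra-1(10),4,11(13)-trien-6α,12-olide | C1/C(C)=C\[C@@H](O[Si](C)(C)C(C)(C)C)C/C(C)=C/[C@H]2OC(=O)C(=C)[C@@H]2[C@H]1O[Si](CC)(CC)CC | intermediate
20 | (1(10)Z,4E)-2α-(tert-butyldimethylsilyloxy)-8α-hydroxygermacra-1(10),4,11(13)-trien-6α,12-olide | C1/C(C)=C\[C@@H](O[Si](C)(C)C(C)(C)C)C/C(C)=C/[C@H]2OC(=O)C(=C)[C@@H]2[C@H]1O | intermediate
21 | angelic acid | C/C=C(/C)C(=O)O | starting material
22 | angelic 2,4,6-trichlorobenzoic anhydride | C/C=C(/C)C(=O)OC(=O)c1c(Cl)cc(Cl)cc1Cl | intermediate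
23 | (1(10)Z,4E)-8α-angeloyloxy-2α-(tert-butyldimethylsilyloxy)germacra-1(10),4,11(13)-trien-6α,12-olide | C1/C(C)=C\[C@@H](O[Si](C)(C)C(C)(C)C)C/C(C)=C/[C@H]2OC(=O)C(=C)[C@@H]2[C@H]1OC(=O)/C(C)=C\C | intermediate
24 | (1(10)Z,4E)-8α-angeloyloxy-2α-hydroxygermacra-1(10),4,11(13)-trien-6α,12-olide | C1/C(C)=C\[C@@H](O)C/C(C)=C/[C@H]2OC(=O)C(=C)[C@@H]2[C@H]1OC(=O)/C(C)=C\C | intermediate
25 | (4E)-8α-angeloyloxy-1β,10β-epoxy-2α-hydroxygermacra-4,11(13)-dien-6α,12-olide | C1/C(C)=C/[C@H]2OC(=O)C(=C)[C@@H]2[C@@H](OC(=O)/C(C)=C\C)C[C@]2(C)O[C@@H]2[C@H]1O | intermediate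
26 | CNP0388761.1 | C=C1C(=O)O[C@H]2[C@H]1[C@@H](OC(=O)/C(C)=C\C)C[C@]1(C)O[C@@H]1[C@@H](O)C[C@@]1(C)O[C@H]21 | target

## Step count and risks
Total step count: 10.

Longest linear sequence: 9 (steps 1–4 and 6–10; step 5 is a one-step branch).

**Step 8 (closure of the ten-membered ring).**
- Risk: a conjugated, β,β-disubstituted enal is a sluggish acceptor at 1 mM. Oligomers or protonated allylchromium may win, and C6/C7 rest on C8 alone.
- Fallback: change the order of ring formation, setting out from 14.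
- The enal of 14 is epoxidised first with H2O2 and 2-[diphenyl(trimethylsilyloxy)methyl]pyrrolidine (iminium catalysis, antipode giving 4R,5S) to give epoxy aldehyde F1.
- Cross-metathesis with 15 as in step 7 gives epoxy bromide F2.
- The CrCl2 closure then runs on a non-conjugated, more electrophilic α,β-epoxy aldehyde. After the same acid treatment it gives epoxy alcohol F3.
- Angeloylation as in step 9 gives silyl epoxy angelate F4, and HF·pyridine gives epoxy dienol F5.
- VO(acac)2/tBuOOH epoxidises the remaining 1(10) olefin, and the route is rejoined at 26.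

**Step 7 (cross-metathesis).**
- Risk: a hindered allylic silyl ether has to pair with a bulky electron-poor 1,1-disubstituted olefin, so conversion may stall.
- Fallback: build the same unit by carbonyl chemistry, setting out from 9.
- Ozone with Me2S work-up cleaves the vinyl group in preference to the electron-poor enamide olefin and gives silyloxy aldehyde F6.
- A Morita–Baylis–Hillman reaction with methyl acrylate and DABCO gives hydroxy acrylate F7 (C7 epimers, both usable).
- PBr3 gives, with allylic transposition, bromo enoate amide F8.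
- Cp2Zr(H)Cl reduces only the amide to give bromo enoate enal F9.
- The aldol/silylation of step 6 brings the material back at 16.

**Step 10 (four stereocentres from one peracid treatment).**
- Risk: the face selectivity at C4=C5 of a Z,E ring is inferred, not known, and peracid acidity could open the first oxirane.
- Fallback: replace substrate control by stepwise directed and reagent control, setting out from 23.
- 24 is isolated after HF·pyridine and converted into 25 with VO(acac)2/tBuOOH (metal-alkoxide delivery).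
- The 4,5-olefin is then oxidised with the dioxirane from the fructose-derived ketone catalyst and KHSO5 at buffered pH, the ketone antipode being chosen for 4R,5R.
- The route is rejoined at 26, and no compound outside the list is made.

## Further compounds
F1 | step 8 | (2S,3R)-epoxide of 14 at the enal olefin (4R,5S in germacrane numbering), vinyl group intact | C=C[C@@H](O[Si](CC)(CC)CC)C/C(C)=C\[C@@H](O[Si](C)(C)C(C)(C)C)C[C@@]1(C)O[C@@H]1C=O
F2 | step 8 | 4,5-epoxide of 16 (epoxy aldehyde allylic bromide) | COC(=O)/C(CBr)=C/[C@@H](O[Si](CC)(CC)CC)C/C(C)=C\[C@@H](O[Si](C)(C)C(C)(C)C)C[C@@]1(C)O[C@@H]1C=O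
F3 | step 8 | (1(10)Z)-2α-(tert-butyldimethylsilyloxy)-4α,5β-epoxy-8α-hydroxygermacra-1(10),11(13)-dien-6α,12-olide | C1/C(C)=C\[C@@H](O[Si](C)(C)C(C)(C)C)C[C@@]2(C)O[C@@H]2[C@H]3OC(=O)C(=C)[C@@H]3[C@H]1O
F4 | step 8 | (1(10)Z)-8α-angeloyloxy-2α-(tert-butyldimethylsilyloxy)-4α,5β-epoxygermacra-1(10),11(13)-dien-6α,12-olide | C1/C(C)=C\[C@@H](O[Si](C)(C)C(C)(C)C)C[C@@]2(C)O[C@@H]2[C@H]3OC(=O)C(=C)[C@@H]3[C@H]1OC(=O)/C(C)=C\C
F5 | step 8 | (1(10)Z)-8α-angeloyloxy-4α,5β-epoxy-2α-hydroxygermacra-1(10),11(13)-dien-6α,12-olide | C1/C(C)=C\[C@@H](O)C[C@@]2(C)O[C@@H]2[C@H]3OC(=O)C(=C)[C@@H]3[C@H]1OC(=O)/C(C)=C\C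
F6 | step 7 | (2Z,5S)-N-methoxy-N,3-dimethyl-6-oxo-5-(triethylsilyloxy)hex-2-enamide | CON(C)C(=O)/C=C(/C)C[C@H](O[Si](CC)(CC)CC)C=O
F7 | step 7 | methyl (4S,6Z)-3-hydroxy-8-[methoxy(methyl)amino]-6-methyl-2-methylidene-8-oxo-4-(triethylsilyloxy)oct-6-enoate (C3 epimers) | CON(C)C(=O)/C=C(/C)C[C@H](O[Si](CC)(CC)CC)C(O)C(=C)C(=O)OC
F8 | step 7 | methyl (2Z,4S,6Z)-2-(bromomethyl)-8-[methoxy(methyl)amino]-6-methyl-8-oxo-4-(triethylsilyloxy)octa-2,6-dienoate | CON(C)C(=O)/C=C(/C)C[C@H](O[Si](CC)(CC)CC)/C=C(\CBr)C(=O)OC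
F9 | step 7 | methyl (2Z,4S,6Z)-2-(bromomethyl)-6-methyl-8-oxo-4-(triethylsilyloxy)octa-2,6-dienoate | O=C/C=C(/C)C[C@H](O[Si](CC)(CC)CC)/C=C(\CBr)C(=O)OC
F0 | step 10 | none | none
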